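**Retrosynthetic overview**
- The target comes from its penta-TBS ether 17 by desilylation. Compound 17 comes from its C6 epimer 16 by acid epimerisation through the C6 benzylic cation.
- Compound 16 is opened at C6–C6a: a rhodium carbenoid at the lactone α-carbon C6a (ring A) inserts into a C6–H bond and closes ring B.
- The strategy rests on the C6–H bond of the aryl-methyl ether in the chain C3a–C4H2–O5–C6H2–Ar2. O5 and the electron-rich Ar2 activate it, and it lies five atoms from C6a.
- Ring A is made first. An Evans syn-aldol of a succinate imide with silylated 3,4,5-trihydroxybenzaldehyde, followed by lactonisation, sets C3 and C3a. Auxiliary removal, O-alkylation with the Ar2-methyl imidate and diazo transfer give the precursor 15.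

Key step: step 10

Remark: numbering follows tetrahydro-1H,3H-furo[3,4-c]furan-1-one (C1 carbonyl, O2, C3, C3a, C4, O5, C6, C6a); Ar1 (on C3) is the 3,4,5-trioxygenated ring, Ar2 (on C6) the 3,4-dioxygenated ring, TBS is tert-butyldimethylsilyl. The insertion is taken to place Ar2 endo (cis to C1) under kinetic control, so the exo configuration at C6 is installed in a separate step.

**Route**

Step 1
Reactants: 1 3,4,5-trihydroxybenzaldehyde
Product: 2 3,4,5-tris(TBSO)benzaldehyde
Conditions: TBSCl (3.6 equiv), imidazole, DMF, 0 °C to rt, argon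
Reagents that add atoms: tert-butyldimethylsilyl chloride, CC(C)(C)[Si](C)(C)Cl
Why: Silyl ether formation with TBSCl/imidazole in DMF should cap all three phenols, including the crowded central one, and leaves the aldehyde untouched; no stereocentre is involved.

Step 2
Reactants: 3 3,4-dihydroxybenzaldehyde
Product: 4 3,4-bis(TBSO)benzaldehyde
Conditions: TBSCl (2.4 equiv), imidazole, DMF, rt
Reagents that add atoms: tert-butyldimethylsilyl chloride, CC(C)(C)[Si](C)(C)Cl
Why: The same silyl ether formation on a catechol, a routine protection that should proceed cleanly.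

Step 3
Reactants: 4 3,4-bis(TBSO)benzaldehyde
Product: 5 [3,4-bis(TBSO)phenyl]methanol
Conditions: NaBH4, MeOH–THF, 0 °C
Reagents that add atoms: none
Why: Borohydride reduction of an aromatic aldehyde is fast at 0 °C, and aryl silyl ethers should survive the short exposure.

Step 4
Reactants: 5 [3,4-bis(TBSO)phenyl]methanol
Product: 6 [3,4-bis(TBSO)phenyl]methyl 2,2,2-trichloroacetimidate
Conditions: Cl3CCN, DBU (10 mol%), CH2Cl2, 0 °C; used after filtration through Et3N-deactivated silica
Reagents that add atoms: trichloroacetonitrile, N#CC(Cl)(Cl)Cl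
Why: Base-catalysed addition of the benzylic alkoxide to trichloroacetonitrile (imidate formation as for 4-methoxybenzyl trichloroacetimidate) should give the activated benzyl donor without touching the silyl ethers.

Step 5
Reactants: 7 (S)-4-benzyl-2-oxazolidinone; 8 methyl 4-chloro-4-oxobutanoate
Product: 9 methyl 4-[(4S)-4-benzyl-2-oxo-1,3-oxazolidin-3-yl]-4-oxobutanoate
Conditions: n-BuLi, THF, −78 °C; then 8, −78 to 0 °C
Reagents that add atoms: none
Why: N-acylation of the lithiated oxazolidinone by the acid chloride is much faster than attack at the methyl ester, so the succinate imide should form selectively.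

Step 6
Reactants: 9 methyl 4-[(4S)-4-benzyl-2-oxo-1,3-oxazolidin-3-yl]-4-oxobutanoate; 2 3,4,5-tris(TBSO)benzaldehyde
Product: 11 (4S)-4-benzyl-3-{[(2S,3S)-5-oxo-2-[3,4,5-tris(TBSO)phenyl]oxolan-3-yl]carbonyl}-1,3-oxazolidin-2-one (trans lactone), via open-chain syn-aldol adduct 10 (not isolated)
Conditions: Bu2BOTf, iPr2NEt, CH2Cl2, 0 °C; 2, −78 to 0 °C; pH 7 buffer, MeOH, H2O2, 0 °C; crude, PPTS (cat.), PhMe, 50 °C
Reagents that add atoms: none
Why: Evans syn-aldol: the imide (not the ester) is enolised to the Z-dibutylboron enolate, which should add to the aldehyde through a Zimmerman–Traxler chair on the face away from the benzyl group of the auxiliary, setting both centres as (3S,4S) in 10 (later C3a and C3); the γ-hydroxy ester then lactonises, and a syn aldol necessarily gives the 4,5-trans lactone.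

Step 7
Reactants: 11 (4S)-4-benzyl-3-{[(2S,3S)-5-oxo-2-[3,4,5-tris(TBSO)phenyl]oxolan-3-yl]carbonyl}-1,3-oxazolidin-2-one
Product: 12 (4R,5S)-4-(hydroxymethyl)-5-[3,4,5-tris(TBSO)phenyl]oxolan-2-one
Conditions: NaBH4, THF–H2O (4:1), 0 °C; aq. NH4Cl quench at 0 °C
Reagents that add atoms: none
Why: Reductive removal of the auxiliary: borohydride in wet THF should reduce the activated exocyclic imide carbonyl to the primary alcohol much faster than the lactone, without touching a stereocentre (the descriptor at C4 changes only through priorities); the cold buffered quench is meant to stop the alkoxide from migrating the lactone.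

Step 8
Reactants: 12 (4R,5S)-4-(hydroxymethyl)-5-[3,4,5-tris(TBSO)phenyl]oxolan-2-one; 6 [3,4-bis(TBSO)phenyl]methyl 2,2,2-trichloroacetimidate
Product: 13 (4R,5S)-4-({[3,4-bis(TBSO)phenyl]methoxy}methyl)-5-[3,4,5-tris(TBSO)phenyl]oxolan-2-one
Conditions: CSA (5 mol%), CH2Cl2, 4 Å MS, 0 °C to rt
Reagents that add atoms: none
Why: Acid-catalysed trichloroacetimidate O-alkylation: the protonated imidate should release an electron-rich benzylic cation that the primary alcohol captures, under non-basic conditions that avoid translactonisation and enolate chemistry.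

Step 9
Reactants: 13 (4R,5S)-4-({[3,4-bis(TBSO)phenyl]methoxy}methyl)-5-[3,4,5-tris(TBSO)phenyl]oxolan-2-one
Product: 15 (4R,5S)-3-diazo-4-({[3,4-bis(TBSO)phenyl]methoxy}methyl)-5-[3,4,5-tris(TBSO)phenyl]oxolan-2-one, via alpha-trifluoroacetyl lactone 14 (not isolated)
Conditions: LiN(SiMe3)2, THF, −78 °C; CF3CO2CH2CF3; cold 1 M HCl wash; then 4-acetamidobenzenesulfonyl azide, Et3N, H2O (1 equiv), MeCN, rt
Reagents that add atoms: 4-acetamidobenzenesulfonyl azide, CC(=O)Nc1ccc(cc1)S(=O)(=O)N=[N+]=[N-] (the two diazo nitrogens); 2,2,2-trifluoroethyl trifluoroacetate, O=C(OCC(F)(F)F)C(F)(F)F (trifluoroacetyl group, kept only in 14)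
Why: Detrifluoroacetylative diazo transfer (a deacylative Regitz transfer): the lithium enolate is trifluoroacetylated at the α-carbon, and the activated 1,3-dicarbonyl should accept the diazo group from the sulfonyl azide and lose the trifluoroacetyl group as the N-acyl sulfonamide; it is chosen over formylation with NaH and ethyl formate because it is short and cold, which suits the aryl silyl ethers.

Step 10
Reactants: 15 (4R,5S)-3-diazo-4-({[3,4-bis(TBSO)phenyl]methoxy}methyl)-5-[3,4,5-tris(TBSO)phenyl]oxolan-2-one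
Product: 16 (3S,3aR,6R,6aS)-6-[3,4-bis(TBSO)phenyl]-3-[3,4,5-tris(TBSO)phenyl]tetrahydro-1H,3H-furo[3,4-c]furan-1-one (cis-fused, Ar1 exo, Ar2 endo)
Conditions: Rh2(OAc)4 (2 mol%), CH2Cl2, rt, slow addition of 15
Reagents that add atoms: none
Why: Rh2(OAc)4 takes up the diazo carbon, N2 leaves, and the electrophilic divalent rhodium carbenoid at C6a inserts into a benzylic C6–H bond through a concerted, asynchronous three-centre transition state in which the positive charge building at C6 is carried by O5 and the para-silyloxy group of Ar2. The closest known reaction type is the dirhodium-catalysed 1,5 C–H insertion of α-diazo-γ-butyrolactones into benzylic ether C–H bonds, which gives furofuranones. Ring B closes as a five-membered ring by 1,5-insertion (C6a, C3a, C4, O5, C6), and because the tether hangs from C3a it reaches only the syn face of C6a, so the fusion is cis and C6a (S) is set by C3a. At C6 the insertion goes with retention into the hydrogen that lets Ar2 turn away from the carboxylate wall of the catalyst and lie over the lactone carbonyl, so Ar2 should come out endo, cis to C1, as (6R); the exo configuration of the target is therefore installed in step 11. The step needs chemoselectivity for insertion over 1,2-hydride shift from C3a–H, oxonium-ylide formation at O5 and carbene dimerisation, which the doubly activated C6–H bond, the five-membered transition state, slow addition of 15 and a non-coordinating solvent should secure.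

Step 11
Reactants: 16 (3S,3aR,6R,6aS)-6-[3,4-bis(TBSO)phenyl]-3-[3,4,5-tris(TBSO)phenyl]tetrahydro-1H,3H-furo[3,4-c]furan-1-one
Product: 17 (3S,3aR,6S,6aS)-6-[3,4-bis(TBSO)phenyl]-3-[3,4,5-tris(TBSO)phenyl]tetrahydro-1H,3H-furo[3,4-c]furan-1-one (cis-fused, both aryl groups exo)
Conditions: BF3·OEt2 (20 mol%), CH2Cl2, −40 to 0 °C; Et3N quench; unchanged 16 separated and resubmitted
Reagents that add atoms: none
Why: Lewis-acid-catalysed epimerisation of a benzylic ether centre, the reaction type by which furofuran lignans are interconverted at their aryl-bearing carbons: coordination at O5 should ionise C6–O5 to the benzylic cation stabilised by the para-silyloxy group, the C4 oxygen recloses ring B, and under reversible conditions the isomer with Ar2 on the convex face and trans to C1 is expected to accumulate; C3a and C6a are not touched, and any ionisation at C3 can only return Ar1 to the favoured exo position.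

Step 12
Reactants: 17 (3S,3aR,6S,6aS)-6-[3,4-bis(TBSO)phenyl]-3-[3,4,5-tris(TBSO)phenyl]tetrahydro-1H,3H-furo[3,4-c]furan-1-one
Product: 18 (3S,3aR,6S,6aS)-6-(3,4-dihydroxyphenyl)-3-(3,4,5-trihydroxyphenyl)tetrahydro-1H,3H-furo[3,4-c]furan-1-one (CNP0290035.1)
Conditions: TBAF (6 equiv), AcOH (8 equiv), THF, 0 °C to rt, argon
Reagents that add atoms: none
Why: Fluoride-mediated cleavage of aryl silyl ethers, buffered with acetic acid so that no phenoxide forms, since a phenoxide para to C3 or C6 could expel the carboxylate or alkoxide as a quinone methide; the four stereocentres are not involved.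

**Compound list**
1 | 3,4,5-trihydroxybenzaldehyde | O=Cc1cc(O)c(O)c(O)c1 | starting material
2 | 3,4,5-tris(TBSO)benzaldehyde | O=Cc1cc(O[Si](C)(C)C(C)(C)C)c(O[Si](C)(C)C(C)(C)C)c(O[Si](C)(C)C(C)(C)C)c1 | intermediate
3 | 3,4-dihydroxybenzaldehyde | O=Cc1ccc(O)c(O)c1 | starting material
4 | 3,4-bis(TBSO)benzaldehyde | O=Cc1ccc(O[Si](C)(C)C(C)(C)C)c(O[Si](C)(C)C(C)(C)C)c1 | intermediate
5 | [3,4-bis(TBSO)phenyl]methanol | OCc1ccc(O[Si](C)(C)C(C)(C)C)c(O[Si](C)(C)C(C)(C)C)c1 | intermediate
6 | [3,4-bis(TBSO)phenyl]methyl 2,2,2-trichloroacetimidate | N=C(OCc1ccc(O[Si](C)(C)C(C)(C)C)c(O[Si](C)(C)C(C)(C)C)c1)C(Cl)(Cl)Cl | intermediate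
7 | (S)-4-benzyl-2-oxazolidinone | O=C1N[C@@H](Cc2ccccc2)CO1 | starting material
8 | methyl 4-chloro-4-oxobutanoate | COC(=O)CCC(Cl)=O | starting material
9 | methyl 4-[(4S)-4-benzyl-2-oxo-1,3-oxazolidin-3-yl]-4-oxobutanoate | COC(=O)CCC(=O)N1[C@@H](Cc2ccccc2)COC1=O | intermediate
10 | methyl (3S,4S)-3-{[(4S)-4-benzyl-2-oxo-1,3-oxazolidin-3-yl]carbonyl}-4-hydroxy-4-[3,4,5-tris(TBSO)phenyl]butanoate | O[C@H](c1cc(O[Si](C)(C)C(C)(C)C)c(O[Si](C)(C)C(C)(C)C)c(O[Si](C)(C)C(C)(C)C)c1)[C@@H](C(=O)N1[C@@H](Cc2ccccc2)COC1=O)CC(=O)OC | intermediate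
11 | (4S)-4-benzyl-3-{[(2S,3S)-5-oxo-2-[3,4,5-tris(TBSO)phenyl]oxolan-3-yl]carbonyl}-1,3-oxazolidin-2-one | O=C1O[C@H](c2cc(O[Si](C)(C)C(C)(C)C)c(O[Si](C)(C)C(C)(C)C)c(O[Si](C)(C)C(C)(C)C)c2)[C@@H](C(=O)N2[C@@H](Cc3ccccc3)COC2=O)C1 | intermediate
12 | (4R,5S)-4-(hydroxymethyl)-5-[3,4,5-tris(TBSO)phenyl]oxolan-2-one | O=C1O[C@H](c2cc(O[Si](C)(C)C(C)(C)C)c(O[Si](C)(C)C(C)(C)C)c(O[Si](C)(C)C(C)(C)C)c2)[C@@H](CO)C1 | intermediate
13 | (4R,5S)-4-({[3,4-bis(TBSO)phenyl]methoxy}methyl)-5-[3,4,5-tris(TBSO)phenyl]oxolan-2-one | O=C1O[C@H](c2cc(O[Si](C)(C)C(C)(C)C)c(O[Si](C)(C)C(C)(C)C)c(O[Si](C)(C)C(C)(C)C)c2)[C@@H](COCc2ccc(O[Si](C)(C)C(C)(C)C)c(O[Si](C)(C)C(C)(C)C)c2)C1 | intermediate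
14 | (4R,5S)-4-({[3,4-bis(TBSO)phenyl]methoxy}methyl)-3-(trifluoroacetyl)-5-[3,4,5-tris(TBSO)phenyl]oxolan-2-one (C3 epimers and enol) | O=C1O[C@H](c2cc(O[Si](C)(C)C(C)(C)C)c(O[Si](C)(C)C(C)(C)C)c(O[Si](C)(C)C(C)(C)C)c2)[C@@H](COCc2ccc(O[Si](C)(C)C(C)(C)C)c(O[Si](C)(C)C(C)(C)C)c2)C1C(=O)C(F)(F)F | intermediate
15 | (4R,5S)-3-diazo-4-({[3,4-bis(TBSO)phenyl]methoxy}methyl)-5-[3,4,5-tris(TBSO)phenyl]oxolan-2-one | O=C1O[C@H](c2cc(O[Si](C)(C)C(C)(C)C)c(O[Si](C)(C)C(C)(C)C)c(O[Si](C)(C)C(C)(C)C)c2)[C@@H](COCc2ccc(O[Si](C)(C)C(C)(C)C)c(O[Si](C)(C)C(C)(C)C)c2)C1=[N+]=[N-] | intermediate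
16 | (3S,3aR,6R,6aS)-6-[3,4-bis(TBSO)phenyl]-3-[3,4,5-tris(TBSO)phenyl]tetrahydro-1H,3H-furo[3,4-c]furan-1-one | O=C1O[C@H](c2cc(O[Si](C)(C)C(C)(C)C)c(O[Si](C)(C)C(C)(C)C)c(O[Si](C)(C)C(C)(C)C)c2)[C@H]2CO[C@@H](c3ccc(O[Si](C)(C)C(C)(C)C)c(O[Si](C)(C)C(C)(C)C)c3)[C@@H]12 | intermediate
17 | (3S,3aR,6S,6aS)-6-[3,4-bis(TBSO)phenyl]-3-[3,4,5-tris(TBSO)phenyl]tetrahydro-1H,3H-furo[3,4-c]furan-1-one | O=C1O[C@H](c2cc(O[Si](C)(C)C(C)(C)C)c(O[Si](C)(C)C(C)(C)C)c(O[Si](C)(C)C(C)(C)C)c2)[C@H]2CO[C@H](c3ccc(O[Si](C)(C)C(C)(C)C)c(O[Si](C)(C)C(C)(C)C)c3)[C@@H]12 | intermediate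
18 | (3S,3aR,6S,6aS)-6-(3,4-dihydroxyphenyl)-3-(3,4,5-trihydroxyphenyl)tetrahydro-1H,3H-furo[3,4-c]furan-1-one | O=C1O[C@H](c2cc(O)c(O)c(O)c2)[C@H]2CO[C@H](c3ccc(O)c(O)c3)[C@@H]12 | target

**Step count**
Total steps: 12. Longest linear sequence: 8 steps (steps 5 to 12 from 7 and 8; equally 1, 6 to 12 from 1 and 2, 3, 4, 8 to 12 from 3).

**Steps most likely to fail**

Step 10. The carbenoid may be diverted before it reaches C6–H: 1,2-hydride shift from C3a–H to a butenolide, attack on O5 to an oxonium ylide, or dimerisation. Fallback (sets out from 12, returns at 17), in which ring B is closed through the C6 cation instead: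
- Catalytic DBU in CH2Cl2 moves the lactone of 12 onto the primary hydroxyl and should give the isomeric lactone (4R)-4-{(S)-hydroxy[3,4,5-tris(TBSO)phenyl]methyl}oxolan-2-one F1.
- Et3SiCl and imidazole convert it into the triethylsilyl ether F2.
- The lithium enolate of F2 (LiN(SiMe3)2, THF, −78 °C) should add to aldehyde 4 anti to the C4 substituent, which is the relative configuration a cis-fused furofuranone needs, and give the aldol adduct (3S,4R)-3-{hydroxy[3,4-bis(TBSO)phenyl]methyl}-4-{(S)-[3,4,5-tris(TBSO)phenyl](triethylsilyloxy)methyl}oxolan-2-one F3 as carbinol epimers.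
- CSA in wet CH2Cl2 removes the triethylsilyl group to give the diol F4 and lets the lactone migrate back to the C3 hydroxyl to give the hydroxymethyl lactone F5. It also ionises the C6 carbinol, so that the C4 hydroxyl closes ring B on the benzylic cation, cis-fused and with Ar2 on the convex face, which is 17. Both carbinol epimers converge on the same cation.

Step 11. The equilibration may stall or lose selectivity: the equilibrium may not lie far enough on the exo side, ionisation may occur at the lactone carbon C3 as well, or the Lewis acid may strip silyl ethers. Fallback (sets out from 16, returns at 18):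
- 16 is desilylated first (TBAF, AcOH, THF, 0 °C) to the C6 epimer of the target, (3S,3aR,6R,6aS)-6-(3,4-dihydroxyphenyl)-3-(3,4,5-trihydroxyphenyl)tetrahydro-1H,3H-furo[3,4-c]furan-1-one F6.
- The epimerisation is then run on the free phenol in dilute acid (0.1 M HCl, MeCN–H2O, rt, argon). The free para-hydroxyl of Ar2 opens C6–O5 to the protonated quinone methide far more easily than a silyl ether does, and ring B recloses to the exo isomer 18, which is separated from remaining F6 by reversed-phase chromatography.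

Step 7. The liberated primary alkoxide may attack the lactone carbonyl and migrate the lactone (translactonisation), the lactone may be over-reduced, or aryl silyl ethers may be lost in the basic medium. Fallback (sets out from 11, returns at 12):
- LiOH/H2O2 (THF–H2O, 0 °C, short contact) hydrolyses the imide to (2S,3S)-5-oxo-2-[3,4,5-tris(TBSO)phenyl]oxolane-3-carboxylic acid F7, in which a carboxylate cannot migrate the lactone.
- BH3·SMe2 (THF, 0 °C) then reduces the acid in the presence of the lactone to 12 under non-basic conditions.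

**Further compounds**
F1 | step 10 | (4R)-4-{(S)-hydroxy[3,4,5-tris(TBSO)phenyl]methyl}oxolan-2-one | O[C@H](c1cc(O[Si](C)(C)C(C)(C)C)c(O[Si](C)(C)C(C)(C)C)c(O[Si](C)(C)C(C)(C)C)c1)[C@H]1COC(=O)C1
F2 | step 10 | (4R)-4-{(S)-[3,4,5-tris(TBSO)phenyl](triethylsilyloxy)methyl}oxolan-2-one | CC[Si](CC)(CC)O[C@H](c1cc(O[Si](C)(C)C(C)(C)C)c(O[Si](C)(C)C(C)(C)C)c(O[Si](C)(C)C(C)(C)C)c1)[C@H]1COC(=O)C1
F3 | step 10 | (3S,4R)-3-{hydroxy[3,4-bis(TBSO)phenyl]methyl}-4-{(S)-[3,4,5-tris(TBSO)phenyl](triethylsilyloxy)methyl}oxolan-2-one (carbinol epimers) | CC[Si](CC)(CC)O[C@H](c1cc(O[Si](C)(C)C(C)(C)C)c(O[Si](C)(C)C(C)(C)C)c(O[Si](C)(C)C(C)(C)C)c1)[C@H]1COC(=O)[C@@H]1C(O)c1ccc(O[Si](C)(C)C(C)(C)C)c(O[Si](C)(C)C(C)(C)C)c1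
F4 | step 10 | (3S,4R)-3-{hydroxy[3,4-bis(TBSO)phenyl]methyl}-4-{(S)-hydroxy[3,4,5-tris(TBSO)phenyl]methyl}oxolan-2-one (carbinol epimers) | O[C@H](c1cc(O[Si](C)(C)C(C)(C)C)c(O[Si](C)(C)C(C)(C)C)c(O[Si](C)(C)C(C)(C)C)c1)[C@H]1COC(=O)[C@@H]1C(O)c1ccc(O[Si](C)(C)C(C)(C)C)c(O[Si](C)(C)C(C)(C)C)c1
F5 | step 10 | (3S,4R,5S)-3-{hydroxy[3,4-bis(TBSO)phenyl]methyl}-4-(hydroxymethyl)-5-[3,4,5-tris(TBSO)phenyl]oxolan-2-one (carbinol epimers) | O=C1O[C@H](c2cc(O[Si](C)(C)C(C)(C)C)c(O[Si](C)(C)C(C)(C)C)c(O[Si](C)(C)C(C)(C)C)c2)[C@@H](CO)[C@H]1C(O)c1ccc(O[Si](C)(C)C(C)(C)C)c(O[Si](C)(C)C(C)(C)C)c1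
F6 | step 11 | (3S,3aR,6R,6aS)-6-(3,4-dihydroxyphenyl)-3-(3,4,5-trihydroxyphenyl)tetrahydro-1H,3H-furo[3,4-c]furan-1-one | O=C1O[C@H](c2cc(O)c(O)c(O)c2)[C@H]2CO[C@@H](c3ccc(O)c(O)c3)[C@@H]12
F7 | step 7 | (2S,3S)-5-oxo-2-[3,4,5-tris(TBSO)phenyl]oxolane-3-carboxylic acid | O=C1O[C@H](c2cc(O[Si](C)(C)C(C)(C)C)c(O[Si](C)(C)C(C)(C)C)c(O[Si](C)(C)C(C)(C)C)c2)[C@@H](C(=O)O)C1
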